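**Retrosynthetic overview**

1. The last step only removes three benzyl ethers. Before it, the butenolide ring (lactone numbering: O1, C2 = lactone C=O, C3 = C–OMe, C4 = C–aryl, C5 = quaternary carbon) is assembled in one operation.
2. Key disconnection: a [2+2+1] opening of the butenolide into an α-ketoester (C5=O1, bearing CO2Me and the chromanylmethyl arm), an aryl ynol ether (C3≡C4) and CO (C2). This joins two fragments of similar size at the fully substituted C5 and sets its R configuration under catalyst control.
3. Enabling feature: C5 carries O1 and an ester, so its precursor is a ketone flanked by a chelating ester carbonyl. C3 carries OMe, so the C3≡C4 alkyne is an oxygen-polarised ynol ether whose aryl-bearing C4 is the nucleophilic end that meets C5.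
4. The ketoester comes from 6-bromo-2,2-dimethyl-2H-chromene (asymmetric epoxidation sets C3 of the chroman, then hydride opening, benzylation, copper-catalysed Grignard opening of methyl glycidate, oxidation). The ynol ether comes from a Negishi coupling.
5. Ring order: the benzene rings and the pyran ring of the chroman are bought; the butenolide is the only ring formed, in the key step.

Key step: step 7

Remark (assumption): the (R,R)-(salen)MnCl catalyst is taken to deliver the (3R,4R)-epoxide of a 2,2-dimethylchromene, the established sense for this substrate class, and the α-ketoester is drawn as its keto tautomer although it should rest mainly as the Z-enol.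

**Route**

Step 1
Reactants: 1 6-bromo-2,2-dimethyl-2H-chromene
Product: 2 (3R,4R)-6-bromo-3,4-epoxy-2,2-dimethylchroman
Conditions: (R,R)-[N,N'-bis(3,5-di-tert-butylsalicylidene)-1,2-cyclohexanediaminato]manganese chloride, i.e. (R,R)-(salen)MnCl (3 mol %), 4-phenylpyridine N-oxide (10 mol %), aq. NaOCl (pH 11.3), CH2Cl2, 0 °C
Reagents that add atoms: sodium hypochlorite, [Na+].[O-]Cl
Why: Jacobsen–Katsuki asymmetric epoxidation, for which cis-configured aryl-conjugated 2,2-dimethylchromenes are the privileged substrate class; the (R,R)-salen ligand steers oxygen transfer to one face of the C3=C4 bond and so sets C3 (and C4) as R.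

Step 2
Reactants: 2 (3R,4R)-6-bromo-3,4-epoxy-2,2-dimethylchroman
Product: 3 (3R)-6-bromo-2,2-dimethylchroman-3-ol
Conditions: LiBHEt3 (1.5 equiv), THF, 0 °C to rt; H2O work-up
Reagents that add atoms: none
Why: Reductive epoxide opening by SN2 hydride attack at the benzylic C4, which is less hindered than C3 next to the quaternary C2, so that the C3–O bond and its R configuration are retained and the aryl bromide is untouched.

Step 3
Reactants: 3 (3R)-6-bromo-2,2-dimethylchroman-3-ol
Product: 4 (3R)-3-(benzyloxy)-6-bromo-2,2-dimethylchroman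
Conditions: NaH, BnBr, n-Bu4NI (cat.), DMF, 0 °C to rt
Reagents that add atoms: benzyl bromide, BrCc1ccccc1
Why: Williamson ether synthesis on the sodium alkoxide, in which the stereocentre is not involved.

Step 4
Reactants: 4 (3R)-3-(benzyloxy)-6-bromo-2,2-dimethylchroman; 5 methyl (2S)-oxirane-2-carboxylate
Product: 7 methyl (2S)-3-[(3R)-3-(benzyloxy)-2,2-dimethylchroman-6-yl]-2-hydroxypropanoate, via arylmagnesium bromide 6 (not isolated)
Conditions: Mg turnings, THF, 40 °C; then CuI (10 mol %), 5 (1.3 equiv), THF, −40 to −20 °C; H2O work-up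
Reagents that add atoms: none
Why: Copper-catalysed SN2 opening of a glycidic ester by an aryl Grignard reagent at the unsubstituted oxirane carbon, which should outrun addition to the ester at −40 °C and leaves C2 of the hydroxy ester with the configuration of 5 (a centre that step 5 removes).

Step 5
Reactants: 7 methyl (2S)-3-[(3R)-3-(benzyloxy)-2,2-dimethylchroman-6-yl]-2-hydroxypropanoate
Product: 8 methyl 3-[(3R)-3-(benzyloxy)-2,2-dimethylchroman-6-yl]-2-oxopropanoate
Conditions: Dess–Martin periodinane (1.3 equiv), CH2Cl2, 0 °C to rt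
Reagents that add atoms: none
Why: Dess–Martin oxidation of the α-hydroxy ester to the α-ketoester under neutral, non-enolising conditions that should avoid aldol self-condensation, with the chroman centre remote from the reaction site.

Step 6
Reactants: 9 2-chloro-1,1-dimethoxyethane; 10 1,2-bis(benzyloxy)-4-bromobenzene
Product: 13 1,2-bis(benzyloxy)-4-(methoxyethynyl)benzene, via lithium methoxyacetylide 11 (not isolated), via methoxyethynylzinc chloride 12 (not isolated)
Conditions: 9 (1.5 equiv), LiNEt2 (3.2 equiv per 9), THF, −78 to 0 °C; ZnCl2 (1.1 equiv per 9), 0 °C; then 10, Pd(OAc)2 (2 mol %), SPhos (4 mol %), THF, rt to 45 °C; H2O work-up, Et3N-deactivated silica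
Reagents that add atoms: none
Why: Base-induced twofold elimination and deprotonation of the chloroacetal gives the alkoxyacetylide in the flask, and transmetalation to zinc followed by Negishi coupling with the aryl bromide should give the aryl ynol ether without any contact with acid.

Step 7
Reactants: 8 methyl 3-[(3R)-3-(benzyloxy)-2,2-dimethylchroman-6-yl]-2-oxopropanoate; 13 1,2-bis(benzyloxy)-4-(methoxyethynyl)benzene
Product: 14 methyl (2R)-3-[3,4-bis(benzyloxy)phenyl]-2-{[(3R)-3-(benzyloxy)-2,2-dimethylchroman-6-yl]methyl}-4-methoxy-5-oxo-2,5-dihydrofuran-2-carboxylate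
Conditions: [Rh(cod)2]OTf (5 mol %), xylyl-BINAP (6 mol %, the antipode that gives 14, to be fixed by a test run), CO (1 atm), 4 Å molecular sieves, 1,2-dichloroethane, 60 °C, slow addition of 13 (1.5 equiv)
Reagents that add atoms: carbon monoxide, [C-]#[O+]
Why: Proposed new method: a cationic monovalent rhodium–bisphosphine centre is chelated by the vicinal ketone and ester oxygens of the keto tautomer of 8 and binds the ynol ether 13; oxidative cyclisation joins the ketone carbon to the aryl-bearing alkyne carbon and gives an oxarhodacyclopentene, CO inserts into the Rh–C(OMe) bond and C–O reductive elimination releases the butenolide, so that the bond from the quaternary carbon to the aryl-bearing ring carbon, the bond from the lactone carbonyl to the methoxy-bearing carbon and the lactone C–O bond all form in one operation. The closest known reaction types are the Ru3(CO)12-catalysed intermolecular [2+2+1] cyclocoupling of α-ketoesters, internal alkynes and CO to butenolides (hetero-Pauson–Khand reaction), the enantioselective rhodium–bisphosphine oxidative coupling of alkynes with α-ketoesters, and rhodium–BINAP asymmetric Pauson–Khand reactions; new here are the ynol ether partner and the enantioselective carbonylative turnover. The butenolide ring is closed in a three-component [2+2+1] mode, the last event being a five-membered-ring-forming C–O reductive elimination from the six-membered acyl rhodacycle. The new quaternary centre is set by the catalyst: the C2-symmetric bisphosphine blocks one face of the chelated, s-cis-locked ketoester, and the remote (3R) centre of the chroman has no say, so that the minor isomer would be a diastereomer of 14. The step needs regioselectivity and chemoselectivity: the oxygen lone pair of the ynol ether makes its aryl-bearing carbon the nucleophilic terminus, which bonds to the electrophilic ketone carbon while rhodium takes the methoxy-bearing carbon, and chelation singles out the ketone over the ester carbonyl.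

Step 8
Reactants: 14 methyl (2R)-3-[3,4-bis(benzyloxy)phenyl]-2-{[(3R)-3-(benzyloxy)-2,2-dimethylchroman-6-yl]methyl}-4-methoxy-5-oxo-2,5-dihydrofuran-2-carboxylate
Product: 15 methyl (2R)-3-(3,4-dihydroxyphenyl)-2-{[(3R)-3-hydroxy-2,2-dimethyl-3,4-dihydro-2H-chromen-6-yl]methyl}-4-methoxy-5-oxo-2,5-dihydrofuran-2-carboxylate
Conditions: H2 (1 atm), Pd(OH)2/C, EtOAc–MeOH, rt
Reagents that add atoms: none
Why: Catalytic hydrogenolysis of the two aryl benzyl ethers and the alkyl benzyl ether, which should leave the tetrasubstituted conjugated butenolide C=C, the lactone, the esters and both stereocentres (neither on a benzylic C–O bond) untouched.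

**Compound list**

1 | 6-bromo-2,2-dimethyl-2H-chromene | CC1(C)C=Cc2cc(Br)ccc2O1 | starting material
2 | (3R,4R)-6-bromo-3,4-epoxy-2,2-dimethylchroman | O1c2ccc(Br)cc2[C@H]3O[C@H]3C1(C)C | intermediate
3 | (3R)-6-bromo-2,2-dimethylchroman-3-ol | Brc1ccc2c(c1)C[C@@H](O)C(C)(C)O2 | intermediate
4 | (3R)-3-(benzyloxy)-6-bromo-2,2-dimethylchroman | Brc1ccc2c(c1)C[C@@H](OCc1ccccc1)C(C)(C)O2 | intermediate
5 | methyl (2S)-oxirane-2-carboxylate (methyl (S)-glycidate) | COC(=O)[C@@H]1CO1 | starting material
6 | [(3R)-3-(benzyloxy)-2,2-dimethylchroman-6-yl]magnesium bromide | Br[Mg]c1ccc2c(c1)C[C@@H](OCc1ccccc1)C(C)(C)O2 | intermediate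
7 | methyl (2S)-3-[(3R)-3-(benzyloxy)-2,2-dimethylchroman-6-yl]-2-hydroxypropanoate | COC(=O)[C@@H](O)Cc1ccc2c(c1)C[C@@H](OCc1ccccc1)C(C)(C)O2 | intermediate
8 | methyl 3-[(3R)-3-(benzyloxy)-2,2-dimethylchroman-6-yl]-2-oxopropanoate (keto form shown) | COC(=O)C(=O)Cc1ccc2c(c1)C[C@@H](OCc1ccccc1)C(C)(C)O2 | intermediate
9 | 2-chloro-1,1-dimethoxyethane (chloroacetaldehyde dimethyl acetal) | COC(CCl)OC | starting material
10 | 1,2-bis(benzyloxy)-4-bromobenzene | Brc1ccc(OCc2ccccc2)c(OCc2ccccc2)c1 | starting material
11 | lithium methoxyacetylide | [Li]C#COC | intermediate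
12 | methoxyethynylzinc chloride | Cl[Zn]C#COC | intermediate
13 | 1,2-bis(benzyloxy)-4-(methoxyethynyl)benzene | COC#Cc1ccc(OCc2ccccc2)c(OCc2ccccc2)c1 | intermediate
14 | methyl (2R)-3-[3,4-bis(benzyloxy)phenyl]-2-{[(3R)-3-(benzyloxy)-2,2-dimethylchroman-6-yl]methyl}-4-methoxy-5-oxo-2,5-dihydrofuran-2-carboxylate | COC(=O)[C@]1(Cc2ccc3c(c2)C[C@@H](OCc2ccccc2)C(C)(C)O3)OC(=O)C(OC)=C1c1ccc(OCc2ccccc2)c(OCc2ccccc2)c1 | intermediate
15 | methyl (2R)-3-(3,4-dihydroxyphenyl)-2-{[(3R)-3-hydroxy-2,2-dimethyl-3,4-dihydro-2H-chromen-6-yl]methyl}-4-methoxy-5-oxo-2,5-dihydrofuran-2-carboxylate | COC(=O)[C@]1(Cc2ccc3c(c2)C[C@@H](O)C(C)(C)O3)OC(=O)C(OC)=C1c1ccc(O)c(O)c1 | target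

**Step count and risks**

Total steps: 8. Longest linear sequence: 7 steps (steps 1 to 5, then 7 and 8).

Most likely to fail, first: step 7. The ketoester may stay locked as its enol, so that chelation fails and the enol O–H adds to the ynol ether. A Lewis-acid-type [2+2] carbonyl–alkyne metathesis or cyclotrimerisation of the ynol ether may outrun carbonylative closure. Facial selectivity at the new quaternary carbon may be poor. The fallback uses known chemistry (self-regeneration of a stereocentre through a pivalaldehyde dioxolanone, then an intramolecular aldol condensation); it sets out from 7 (this is why 5 is used as its S enantiomer) and comes back at 14. Saponification of 7 (LiOH, THF–H2O) would give (2S)-3-[(3R)-3-(benzyloxy)-2,2-dimethylchroman-6-yl]-2-hydroxypropanoic acid F1. Acetalisation with pivalaldehyde (TsOH cat., pentane, water removal) would give the cis-configured 2-tert-butyl-1,3-dioxolan-4-one F2. Its lithium enolate (LiN(iPr)2, THF, −78 °C) should add to 3,4-bis(benzyloxy)benzaldehyde on the face away from the tert-butyl group, which fixes the quaternary centre in the aldol adduct F3. Dess–Martin oxidation would give the 5-aroyl dioxolanone F4, and NaOMe (cat.) in MeOH at 0 °C would release the tertiary hydroxy keto ester F5. Acylation with methoxyacetyl chloride (pyridine, DMAP cat., CH2Cl2) would give the methoxyacetate F6. Intramolecular aldol condensation of its ester enolate onto the aryl ketone (LiN(SiMe3)2, THF, −78 to 0 °C, then SOCl2–pyridine if the aldol lactone does not dehydrate by itself) would close the butenolide to 14.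

Second: step 6. Elimination to the acetylide may stay incomplete, oxidative addition of the electron-rich aryl bromide may be slow, and the ynol ether may be hydrated during isolation. The fallback sets out from 10 and comes back at 13. Bromine–lithium exchange (n-BuLi, THF, −78 °C) and acylation with N,2-dimethoxy-N-methylacetamide would give 1-[3,4-bis(benzyloxy)phenyl]-2-methoxyethan-1-one F7. Enolisation and O-sulfonylation (KN(SiMe3)2, PhNTf2, THF, −78 °C) would give the (Z)-enol triflate F8. Anti-elimination with KOtBu (THF, −78 °C) would deliver 13, ready for direct use.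

Third: step 4. The aryl Grignard reagent may add to the ester carbonyl, and bromide may open the oxirane. The fallback sets out from 4 and comes back at 8, bypassing 7 and step 5. Bromine–lithium exchange (n-BuLi, THF, −78 °C) and formylation with DMF would give (3R)-3-(benzyloxy)-2,2-dimethylchroman-6-carbaldehyde F9. Horner–Wadsworth–Emmons olefination with methyl 2-[(tert-butyldimethylsilyl)oxy]-2-(dimethoxyphosphoryl)acetate (LiN(SiMe3)2, THF, −78 °C to rt) would give the silyl enol ether of the ketoester F10 (mainly Z, geometry irrelevant). Desilylation (CsF, AcOH, MeCN) would give 8.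

**Further compounds**

F1 | step 7 | (2S)-3-[(3R)-3-(benzyloxy)-2,2-dimethylchroman-6-yl]-2-hydroxypropanoic acid | OC(=O)[C@@H](O)Cc1ccc2c(c1)C[C@@H](OCc1ccccc1)C(C)(C)O2
F2 | step 7 | (2S,5S)-5-{[(3R)-3-(benzyloxy)-2,2-dimethylchroman-6-yl]methyl}-2-tert-butyl-1,3-dioxolan-4-one | CC(C)(C)[C@@H]1OC(=O)[C@H](Cc2ccc3c(c2)C[C@@H](OCc2ccccc2)C(C)(C)O3)O1
F3 | step 7 | (2S,5R)-5-{[3,4-bis(benzyloxy)phenyl](hydroxy)methyl}-5-{[(3R)-3-(benzyloxy)-2,2-dimethylchroman-6-yl]methyl}-2-tert-butyl-1,3-dioxolan-4-one (carbinol epimers) | CC(C)(C)[C@@H]1OC(=O)[C@@](Cc2ccc3c(c2)C[C@@H](OCc2ccccc2)C(C)(C)O3)(C(O)c2ccc(OCc3ccccc3)c(OCc3ccccc3)c2)O1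
F4 | step 7 | (2S,5R)-5-[3,4-bis(benzyloxy)benzoyl]-5-{[(3R)-3-(benzyloxy)-2,2-dimethylchroman-6-yl]methyl}-2-tert-butyl-1,3-dioxolan-4-one | CC(C)(C)[C@@H]1OC(=O)[C@@](Cc2ccc3c(c2)C[C@@H](OCc2ccccc2)C(C)(C)O3)(C(=O)c2ccc(OCc3ccccc3)c(OCc3ccccc3)c2)O1
F5 | step 7 | methyl (2R)-2-{[(3R)-3-(benzyloxy)-2,2-dimethylchroman-6-yl]methyl}-3-[3,4-bis(benzyloxy)phenyl]-2-hydroxy-3-oxopropanoate | COC(=O)[C@@](O)(Cc1ccc2c(c1)C[C@@H](OCc1ccccc1)C(C)(C)O2)C(=O)c1ccc(OCc2ccccc2)c(OCc2ccccc2)c1
F6 | step 7 | methyl (2R)-2-{[(3R)-3-(benzyloxy)-2,2-dimethylchroman-6-yl]methyl}-3-[3,4-bis(benzyloxy)phenyl]-2-[(methoxyacetyl)oxy]-3-oxopropanoate | COC(=O)[C@@](OC(=O)COC)(Cc1ccc2c(c1)C[C@@H](OCc1ccccc1)C(C)(C)O2)C(=O)c1ccc(OCc2ccccc2)c(OCc2ccccc2)c1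
F7 | step 6 | 1-[3,4-bis(benzyloxy)phenyl]-2-methoxyethan-1-one | COCC(=O)c1ccc(OCc2ccccc2)c(OCc2ccccc2)c1
F8 | step 6 | (Z)-1-[3,4-bis(benzyloxy)phenyl]-2-methoxyethenyl trifluoromethanesulfonate | CO/C=C(\OS(=O)(=O)C(F)(F)F)c1ccc(OCc2ccccc2)c(OCc2ccccc2)c1
F9 | step 4 | (3R)-3-(benzyloxy)-2,2-dimethylchroman-6-carbaldehyde | O=Cc1ccc2c(c1)C[C@@H](OCc1ccccc1)C(C)(C)O2
F10 | step 4 | methyl (Z)-3-[(3R)-3-(benzyloxy)-2,2-dimethylchroman-6-yl]-2-[(tert-butyldimethylsilyl)oxy]prop-2-enoate | COC(=O)/C(O[Si](C)(C)C(C)(C)C)=C/c1ccc2c(c1)C[C@@H](OCc1ccccc1)C(C)(C)O2
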